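The pitfall here is to set the two rate constants side by side, since they carry different units and say nothing until the catalysts and the coupling partner are multiplied in.

    starting material + free catalyst → free catalyst + intermediate (k1 = 0.45 M⁻¹ s⁻¹)
    coupling partner + second catalyst + intermediate → second catalyst + target (k2 = 0.58 M⁻² s⁻¹)
    starting material + intermediate → side product (k3 = 0.0081 M⁻¹ s⁻¹)
    crystals ⇌ target, rate k4*(cs4 - [target]) while solid is left; crystals form when [target] > cs4 (cs4 = 0.091 M, k4 = 0.88 s⁻¹)

the same everywhere: starting material 0.20 M; coupling partner 0.500 M; free catalyst 10 mM; second catalyst 38 mM

| run | time |
|---|---|
| cedar | 1.5 min |
| larch | 4.0 min |

- percent here means starting material units held: one side product counts as two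
- what is said of target includes crystals
- crystals is a solid; its amount is given per volume of the solution
- run time (cedar): 1.5 min

* which of these there is most of at the end, counted by the starting material in it, cedar (target / side product / intermediate / starting material)
* which of these there is most of at the end, counted by the starting material in it, larch (target / side product / intermediate / starting material)
* final amount of the leader among these, as a percentage of the starting material charged, in cedar
* final amount of the leader among these, as a percentage of the starting material charged, in larch

How fast does each main step run? Both catalysts come out of their steps unchanged, and I hold the coupling partner at its charge, so each step is pseudo-first-order. Starting material goes at a = 0.00450 s⁻¹ and intermediate at b = 0.0110 s⁻¹. The side step takes intermediate at 0.00162 s⁻¹, slower than b, so I leave it out of the reckoning.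

What does that do to the intermediate? I divide its rate of use by its rate of making, and time drops out: used over made is κ·c(intermediate)/c(starting material), with κ = b/a = 2.45. I call κ the hand-over ratio, the readiness of intermediate to leave over the readiness of starting material to arrive. So intermediate climbs until c(intermediate) reaches c(starting material)/κ, and then falls. With x the fraction of starting material left, the textbook result for two steps in a row gives intermediate as (x − x^κ)/(κ − 1), and the rest is target.

Who leads at the end? With x = exp(−a·t), cedar has starting material 66.7 %, intermediate 20.4 % and target 12.9 %. Larch has starting material 34.0 %, intermediate 18.5 % and target 47.5 %. I commit to starting material leading cedar and target leading larch, knowing that the side step I dropped takes from that target figure.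

The forecast gives starting material at 65 % for cedar and target at 42 % for larch, a lower larch figure than mine, and its grounds are “a slow-then-faster consecutive sequence with a small side-product leak”.

The simulation gives starting material at 65.5 % in cedar and target at 42.1 % in larch. Neither flask is at rest. Made over used, reckoned as c(starting material)/(κ·c(intermediate)) with κ as charged and the side step left out, comes to 1.37 at the end of cedar, and with each step taken net the flask gives 1.31, so in cedar intermediate is still climbing. The same reckoning comes to 0.692 at the end of larch and 0.529 in the flask cedar left until 6.0 min, both below one, and in larch intermediate stands at 18.7 %, down from 20.9 % at 2.00 min. Left until 40.0 min, larch gains a further 48 percentage points of target, reaching 90.0 %, of which 44.5 % stands as crystals.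

The constants were set for the occasion; what happens was integrated by code.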